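**Plan**

- Retrosynthesis: C1 (enol-ether carbon of the 2,3-dihydrofuran) and C6 (enol-lactone carbon of the butenolide) are both at the ketone level and lie 1,6 across the ten-membered carbocycle. The target is therefore a doubly dehydrated bis-hemiketal of a cyclodecane-1,6-dione; the two dehydrations are cut first, then C1 and C6 are rejoined as the ring-fusion alkene of a temporary octalin (ring A: C1–C6; ring B: C1, C6–C10).
- Ring B is cut at C1–C10 (alkenyl triflate plus C10 methyl ketone), then at C6–C7 (Suzuki), giving a ring A iodoenone and a 2,5-dihydrofuran triflate. This dihydrofuran (O bridging C8 and C13) is a second temporary ring, opened at C13–O only after ring B exists.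
- Forward: ring A by ring-closing metathesis; dihydrofuran by oxa-Michael/Dieckmann; C6–C7 coupling; ring B by C1–C10 closure; dihydrofuran opened to C13–OAc and C8–O-methacrylate; ozonolysis of C1=C6 releases the ten-membered ring, whose ketones are caught by C4–OH and the C12 acid; double dehydration.
- Stereochemistry: C4 from (R)-linalool; C8 from a BINOL–titanium glyoxylate-ene reaction; C10 in the ring B closure under control of C8 through the locked dihydrofuran; C7=C11 geometry from the dihydrofuran ring; C5=C6 geometry from the oxygen-bridged bicycle.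

Key step: step 14

Remark: atoms are numbered as in a germacranolide (ring carbons C1–C10, lactone carbons C11–C13, C14 = methyl on C10, C15 = methyl on C4); in this numbering the target is (4R,8R,10S) with C4 cis to C7 across C5=C6.

**Step 1**
Reactants: 1 (R)-(−)-linalool
Product: 2 (3R)-3,7-dimethyl-3-(triethylsilyloxy)octa-1,6-diene
Conditions: Et3SiOTf, 2,6-lutidine, CH2Cl2, −78 → 0 °C
Reagents that add atoms: triethylsilyl trifluoromethanesulfonate, CC[Si](CC)(CC)OS(=O)(=O)C(F)(F)F
Why: Silylation of a tertiary allylic alcohol with a silyl triflate and a hindered base is routine; it masks the future ring oxygen on C4, whose configuration comes unchanged from linalool.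

**Step 2**
Reactants: 2 (3R)-3,7-dimethyl-3-(triethylsilyloxy)octa-1,6-diene
Product: 3 (4R)-4-methyl-4-(triethylsilyloxy)hex-5-enal
Conditions: O3, pyridine, CH2Cl2, −78 °C (Sudan Red 7B end point)
Reagents that add atoms: ozone, [O-][O+]=O
Why: Chemoselective ozonolysis, since the electron-rich trisubstituted alkene reacts well before the monosubstituted vinyl group, and pyridine should give the aldehyde (C1) directly.

**Step 3**
Reactants: 3 (4R)-4-methyl-4-(triethylsilyloxy)hex-5-enal
Product: 4 (6R)-6-methyl-6-(triethylsilyloxy)octa-1,7-dien-3-ol (C3 epimers)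
Conditions: CH2=CHMgBr, THF, −78 → 0 °C; aq. NH4Cl
Reagents that add atoms: vinylmagnesium bromide, C=C[Mg]Br
Why: Grignard 1,2-addition brings in C6; the new carbinol centre forms as a mixture that is removed by oxidation in step 5.

**Step 4**
Reactants: 4 (6R)-6-methyl-6-(triethylsilyloxy)octa-1,7-dien-3-ol
Product: 5 (4R)-4-methyl-4-(triethylsilyloxy)cyclohex-2-en-1-ol (C1 epimers)
Conditions: RuCl2(=CHPh)(PCy3)(H2IMes) (second-generation Grubbs catalyst, 3 mol %), CH2Cl2, 40 °C
Reagents that add atoms: none
Why: Ring-closing metathesis of a 1,7-diene to a cyclohexene closes ring A (C5=C6) with loss of ethylene.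

**Step 5**
Reactants: 5 (4R)-4-methyl-4-(triethylsilyloxy)cyclohex-2-en-1-ol
Product: 6 (4R)-4-methyl-4-(triethylsilyloxy)cyclohex-2-en-1-one
Conditions: MnO2, CH2Cl2, 23 °C
Reagents that add atoms: none
Why: Allylic oxidation of the secondary alcohol with MnO2 gives the enone whose carbonyl carbon is C1.

**Step 6**
Reactants: 6 (4R)-4-methyl-4-(triethylsilyloxy)cyclohex-2-en-1-one
Product: 7 (4R)-2-iodo-4-methyl-4-(triethylsilyloxy)cyclohex-2-en-1-one
Conditions: I2, pyridine, CH2Cl2, 0 → 23 °C
Reagents that add atoms: iodine, II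
Why: α-Iodination of the enone (pyridine conjugate addition, iodination of the enolate, elimination) marks C6 for cross-coupling.

**Step 7**
Reactants: 8 ethyl glyoxylate; 9 isobutylene
Product: 10 ethyl (2R)-2-hydroxy-4-methylpent-4-enoate
Conditions: TiCl2(OiPr)2/(R)-BINOL (10 mol %), 4 Å MS, CH2Cl2, −30 °C
Reagents that add atoms: none
Why: Catalytic asymmetric glyoxylate-ene (carbonyl-ene) reaction, in which the (R)-BINOL titanium complex should shield one aldehyde face and set C8 as (R); the isopropenyl group is the masked C10 methyl ketone.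

**Step 8**
Reactants: 11 acryloyl chloride; 12 2-(trimethylsilyl)ethanol
Product: 13 2-(trimethylsilyl)ethyl acrylate
Conditions: Et3N, CH2Cl2, 0 °C
Reagents that add atoms: none
Why: Simple acylation of a primary alcohol; it supplies C11–C13 with an ester that fluoride can remove late in the presence of acetate and methacrylate.

**Step 9**
Reactants: 10 ethyl (2R)-2-hydroxy-4-methylpent-4-enoate; 13 2-(trimethylsilyl)ethyl acrylate
Product: 15 2-(trimethylsilyl)ethyl (5R)-5-(2-methylprop-2-enyl)-4-oxotetrahydrofuran-3-carboxylate (C3 epimers/enol), via oxa-Michael adduct 14 (not isolated)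
Conditions: PMe3 (10 mol %), THF, 23 °C; then LiN(SiMe3)2 (2.2 equiv), −78 → −40 °C; AcOH
Reagents that add atoms: none
Why: Phosphine-catalysed oxa-Michael addition (O–C13) followed by Dieckmann condensation (C11–C7) from the kinetically formed C11 enolate; the enolisable β-keto ester is the thermodynamic sink and the cold, non-equilibrating base should leave C8 untouched.

**Step 10**
Reactants: 15 2-(trimethylsilyl)ethyl (5R)-5-(2-methylprop-2-enyl)-4-oxotetrahydrofuran-3-carboxylate
Product: 16 2-(trimethylsilyl)ethyl (5R)-5-(2-methylprop-2-enyl)-4-(trifluoromethylsulfonyloxy)-2,5-dihydrofuran-3-carboxylate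
Conditions: Tf2O, i-Pr2NEt, CH2Cl2, −78 °C
Reagents that add atoms: trifluoromethanesulfonic anhydride, O=S(=O)(OS(=O)(=O)C(F)(F)F)C(F)(F)F
Why: O-Triflation of a cyclic β-keto ester; the five-membered ring fixes the C7=C11 geometry so that C12 will be cis to C6 and C13 cis to C8.

**Step 11**
Reactants: 16 2-(trimethylsilyl)ethyl (5R)-5-(2-methylprop-2-enyl)-4-(trifluoromethylsulfonyloxy)-2,5-dihydrofuran-3-carboxylate; 7 (4R)-2-iodo-4-methyl-4-(triethylsilyloxy)cyclohex-2-en-1-one
Product: 18 2-(trimethylsilyl)ethyl (5R)-5-(2-methylprop-2-enyl)-4-[(3R)-3-methyl-6-oxo-3-(triethylsilyloxy)cyclohex-1-enyl]-2,5-dihydrofuran-3-carboxylate, via alkenyl pinacolboronate 17 (not isolated)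
Conditions: B2pin2, PdCl2(dppf) (5 mol %), KOAc, dioxane, 80 °C; then 7, aq. K3PO4, 60 °C
Reagents that add atoms: none
Why: One-pot Miyaura borylation of the enol triflate and Suzuki–Miyaura coupling with the α-iodoenone forms C6–C7 with retention of the alkene geometry.

**Step 12**
Reactants: 18 2-(trimethylsilyl)ethyl (5R)-5-(2-methylprop-2-enyl)-4-[(3R)-3-methyl-6-oxo-3-(triethylsilyloxy)cyclohex-1-enyl]-2,5-dihydrofuran-3-carboxylate
Product: 20 2-(trimethylsilyl)ethyl (5R)-5-(2-methylprop-2-enyl)-4-[(5R)-5-methyl-5-(triethylsilyloxy)-2-(trifluoromethylsulfonyloxy)cyclohex-1-enyl]-2,5-dihydrofuran-3-carboxylate, via lithium enolate 19 (not isolated)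
Conditions: LiBH(s-Bu)3, THF, −78 °C; then N-(5-chloropyridin-2-yl)bis(trifluoromethanesulfonyl)imide, −78 → −20 °C
Reagents that add atoms: N-(5-chloropyridin-2-yl)bis(trifluoromethanesulfonyl)imide, O=S(=O)(N(c1ccc(Cl)cn1)S(=O)(=O)C(F)(F)F)C(F)(F)F
Why: Conjugate hydride reduction of the β-unsubstituted enone gives the C1/C6 enolate regiospecifically, and triflation at −78 °C should outrun O-acylation of the enolate by the cis ester, placing the temporary C1=C6 alkene with its triflate on C1.

**Step 13**
Reactants: 20 2-(trimethylsilyl)ethyl (5R)-5-(2-methylprop-2-enyl)-4-[(5R)-5-methyl-5-(triethylsilyloxy)-2-(trifluoromethylsulfonyloxy)cyclohex-1-enyl]-2,5-dihydrofuran-3-carboxylate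
Product: 21 2-(trimethylsilyl)ethyl (5R)-4-[(5R)-5-methyl-5-(triethylsilyloxy)-2-(trifluoromethylsulfonyloxy)cyclohex-1-enyl]-5-(2-oxopropyl)-2,5-dihydrofuran-3-carboxylate
Conditions: O3, pyridine, CH2Cl2, −78 °C (Sudan Red 7B end point)
Reagents that add atoms: ozone, [O-][O+]=O
Why: Chemoselective ozonolysis of the isolated 1,1-disubstituted alkene, since the triflyloxy diene ester is electron-poor; this unveils the C10 methyl ketone.

**Step 14**
Reactants: 21 2-(trimethylsilyl)ethyl (5R)-4-[(5R)-5-methyl-5-(triethylsilyloxy)-2-(trifluoromethylsulfonyloxy)cyclohex-1-enyl]-5-(2-oxopropyl)-2,5-dihydrofuran-3-carboxylate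
Product: 22 tricyclic alcohol (4R,8R,10S): 1(6)-octalin (ring A C1–C6 with C4(CH3)(OSiEt3); ring B C1, C6–C10 with C10(CH3)(OH)) fused at C7–C8 to the 2,5-dihydrofuran (O on C8 and C13, C7=C11, 2-(trimethylsilyl)ethyl ester on C11)
Conditions: CrCl2 (6 equiv), NiCl2 (5 mol %), DMF, 25 °C
Reagents that add atoms: none
Why: Zerovalent nickel inserts into the C1–OTf bond and hands the alkenyl group to chromium, and the resulting alkenylchromium (trivalent chromium) adds to the C10 ketone; the closest known reaction type is the intramolecular Nozaki–Hiyama–Kishi addition of an alkenyl triflate to a carbonyl group. Ring B closes in the 6-exo-trig mode on the carbonyl carbon and so completes the octalin whose C1=C6 bond is the alkene to be cleaved in step 19. The only new stereocentre, C10, is controlled by C8: the dihydrofuran holds the C8–O bond in the plane of the C7=C11 alkene, which fixes the half-chair of the forming ring with C8–H axial. In that half-chair the methyl group of the ketone should take the axial position on the face of C8–H and the chromium-bound oxygen the in-plane position, because an in-plane methyl group would clash with the C2 methylene of ring A (allylic 1,2-strain); this places C10–O cis to C8–O, as the target needs (10S). The step needs chemoselectivity for the ketone over the ester, which the low reactivity of alkenylchromium reagents toward esters secures, and it needs the C8–O bond β to the ketone to survive, which the non-basic medium secures.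

**Step 15**
Reactants: 22 tricyclic alcohol
Product: 23 bromo diol (4R,8R,10S): octalin with C8–OH, C10–OH, C4–OSiEt3 and an exocyclic C7=C11 bearing CH2Br (C13, cis to C8) and the 2-(trimethylsilyl)ethyl ester (C12, cis to C6)
Conditions: Me2BBr (2.5 equiv), Et3N (0.2 equiv), CH2Cl2, −78 °C; aq. NaHCO3
Reagents that add atoms: bromodimethylborane, CB(C)Br
Why: Regioselective Lewis-acid ether cleavage, in which boron binds the ring oxygen and bromide attacks the less hindered primary allylic C13 in an SN2 manner, so the C8–O bond and the C8 configuration are kept.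

**Step 16**
Reactants: 23 bromo diol
Product: 24 C13 acetate (4R,8R,10S): as 23 with CH2OAc in place of CH2Br
Conditions: Bu4NOAc, acetone, 0 °C
Reagents that add atoms: tetrabutylammonium acetate, CCCC[N+](CCCC)(CCCC)CCCC.CC(=O)[O-]
Why: SN2 displacement of the primary allylic bromide by acetate; the SN2′ position (C7) is fully substituted and the weakly basic medium should not re-close the ether.

**Step 17**
Reactants: 24 C13 acetate
Product: 25 C8 methacrylate (4R,8R,10S): as 24 with C8–O–C(=O)C(CH3)=CH2
Conditions: methacrylic anhydride, Et3N, DMAP (10 mol %), CH2Cl2, 0 → 23 °C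
Reagents that add atoms: methacrylic anhydride, C=C(C)C(=O)OC(=O)C(C)=C
Why: DMAP-catalysed acylation of the only secondary hydroxyl; the tertiary C10–OH does not react, and the ester blocks C8–OH from later hemiketal formation.

**Step 18**
Reactants: 25 C8 methacrylate
Product: 26 hydroxy acid (4R,8R,10S): as 25 with free C4–OH and free C12 carboxylic acid
Conditions: Bu4NF, THF, 0 → 23 °C; AcOH
Reagents that add atoms: none
Why: Fluoride cleaves the 2-(trimethylsilyl)ethyl ester by β-fragmentation and the tertiary triethylsilyl ether in one operation, leaving the acetate and methacrylate in place.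

**Step 19**
Reactants: 26 hydroxy acid
Product: 28 transannular bis-hemiketal (C1(OH) bridged by oxygen to C4; C6 as 5-hydroxybutenolide; C1/C6 epimers), via hydroperoxy hemiketal 27 (not isolated)
Conditions: O3 (Sudan Red 7B end point), CH2Cl2, −78 °C; then Me2S, −78 → 23 °C
Reagents that add atoms: ozone, [O-][O+]=O
Why: Ozonolysis of the most electron-rich, tetrasubstituted C1=C6 alkene ahead of the methacrylate and the C7=C11 enoate turns the octalin into the ten-membered 1,6-dione, whose carbonyl groups are captured at once by C4–OH (at C1) and by the C12 acid (at C6), which should forestall transannular aldol reactions; the two hemiketal centres are not controlled and disappear in step 20.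

**Step 20**
Reactants: 28 transannular bis-hemiketal
Product: 29 target, CNP0394509.1
Conditions: MsCl, Et3N, CH2Cl2, −40 → 0 °C
Reagents that add atoms: none
Why: Sulfonylation and ionisation of both hemiketal hydroxyls followed by loss of H2 and H5 (lactol to cyclic enol ether, hydroxybutenolide to ylidenebutenolide); the tertiary C10–OH should not be sulfonylated, and only the C5=C6 isomer with C4 cis to C7 fits the oxygen-bridged bicycle.

**Compound list**

1 | (R)-(−)-linalool | C=C[C@](C)(O)CCC=C(C)C | starting material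
2 | (3R)-3,7-dimethyl-3-(triethylsilyloxy)octa-1,6-diene | C=C[C@](C)(O[Si](CC)(CC)CC)CCC=C(C)C | intermediate
3 | (4R)-4-methyl-4-(triethylsilyloxy)hex-5-enal | C=C[C@](C)(O[Si](CC)(CC)CC)CCC=O | intermediate
4 | (6R)-6-methyl-6-(triethylsilyloxy)octa-1,7-dien-3-ol (C3 epimers) | C=C[C@](C)(O[Si](CC)(CC)CC)CCC(O)C=C | intermediate
5 | (4R)-4-methyl-4-(triethylsilyloxy)cyclohex-2-en-1-ol (C1 epimers) | C[C@]1(O[Si](CC)(CC)CC)C=CC(O)CC1 | intermediate
6 | (4R)-4-methyl-4-(triethylsilyloxy)cyclohex-2-en-1-one | C[C@]1(O[Si](CC)(CC)CC)C=CC(=O)CC1 | intermediate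
7 | (4R)-2-iodo-4-methyl-4-(triethylsilyloxy)cyclohex-2-en-1-one | C[C@]1(O[Si](CC)(CC)CC)C=C(I)C(=O)CC1 | intermediate
8 | ethyl glyoxylate | CCOC(=O)C=O | starting material
9 | isobutylene | CC(C)=C | starting material
10 | ethyl (2R)-2-hydroxy-4-methylpent-4-enoate | CCOC(=O)[C@H](O)CC(C)=C | intermediate
11 | acryloyl chloride | C=CC(Cl)=O | starting material
12 | 2-(trimethylsilyl)ethanol | C[Si](C)(C)CCO | starting material
13 | 2-(trimethylsilyl)ethyl acrylate | C=CC(=O)OCC[Si](C)(C)C | intermediate
14 | ethyl (2R)-4-methyl-2-{3-oxo-3-[2-(trimethylsilyl)ethoxy]propoxy}pent-4-enoate | CCOC(=O)[C@@H](CC(C)=C)OCCC(=O)OCC[Si](C)(C)C | intermediate (not isolated)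
15 | 2-(trimethylsilyl)ethyl (5R)-5-(2-methylprop-2-enyl)-4-oxotetrahydrofuran-3-carboxylate | C=C(C)C[C@H]1OCC(C(=O)OCC[Si](C)(C)C)C1=O | intermediate
16 | 2-(trimethylsilyl)ethyl (5R)-5-(2-methylprop-2-enyl)-4-(trifluoromethylsulfonyloxy)-2,5-dihydrofuran-3-carboxylate | C=C(C)C[C@H]1OCC(C(=O)OCC[Si](C)(C)C)=C1OS(=O)(=O)C(F)(F)F | intermediate
17 | 2-(trimethylsilyl)ethyl (5R)-5-(2-methylprop-2-enyl)-4-(4,4,5,5-tetramethyl-1,3,2-dioxaborolan-2-yl)-2,5-dihydrofuran-3-carboxylate | C=C(C)C[C@H]1OCC(C(=O)OCC[Si](C)(C)C)=C1B2OC(C)(C)C(C)(C)O2 | intermediate (not isolated)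
18 | 2-(trimethylsilyl)ethyl (5R)-5-(2-methylprop-2-enyl)-4-[(3R)-3-methyl-6-oxo-3-(triethylsilyloxy)cyclohex-1-enyl]-2,5-dihydrofuran-3-carboxylate | C[C@]1(O[Si](CC)(CC)CC)C=C(C(=O)CC1)C2=C(C(=O)OCC[Si](C)(C)C)CO[C@@H]2CC(C)=C | intermediate
19 | lithium enolate of the C5,C6-dihydro derivative of 18 (C1–O–Li, C1=C6) | C[C@]1(O[Si](CC)(CC)CC)CC(=C([O-])CC1)C2=C(C(=O)OCC[Si](C)(C)C)CO[C@@H]2CC(C)=C.[Li+] | intermediate (not isolated)
20 | 2-(trimethylsilyl)ethyl (5R)-5-(2-methylprop-2-enyl)-4-[(5R)-5-methyl-5-(triethylsilyloxy)-2-(trifluoromethylsulfonyloxy)cyclohex-1-enyl]-2,5-dihydrofuran-3-carboxylate | C[C@]1(O[Si](CC)(CC)CC)CC(=C(OS(=O)(=O)C(F)(F)F)CC1)C2=C(C(=O)OCC[Si](C)(C)C)CO[C@@H]2CC(C)=C | intermediate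
21 | 2-(trimethylsilyl)ethyl (5R)-4-[(5R)-5-methyl-5-(triethylsilyloxy)-2-(trifluoromethylsulfonyloxy)cyclohex-1-enyl]-5-(2-oxopropyl)-2,5-dihydrofuran-3-carboxylate | C[C@]1(O[Si](CC)(CC)CC)CC(=C(OS(=O)(=O)C(F)(F)F)CC1)C2=C(C(=O)OCC[Si](C)(C)C)CO[C@@H]2CC(C)=O | intermediate
22 | tricyclic alcohol (4R,8R,10S): 1(6)-octalin with C4(CH3)(OSiEt3) and C10(CH3)(OH), fused at C7–C8 to a 2,5-dihydrofuran carrying the 2-(trimethylsilyl)ethyl ester on C11 | C[C@]1(O)C[C@H]2OCC(C(=O)OCC[Si](C)(C)C)=C2C3=C1CC[C@@](C)(O[Si](CC)(CC)CC)C3 | intermediate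
23 | bromo diol (4R,8R,10S): octalin with C8–OH, C10–OH, C4–OSiEt3, exocyclic C7=C11 with CH2Br cis to C8 and CO2CH2CH2SiMe3 cis to C6 | C[C@]1(O)C[C@@H](O)/C(=C(\CBr)C(=O)OCC[Si](C)(C)C)C2=C1CC[C@@](C)(O[Si](CC)(CC)CC)C2 | intermediate
24 | C13 acetate (4R,8R,10S): as 23 with CH2OAc | C[C@]1(O)C[C@@H](O)/C(=C(\COC(C)=O)C(=O)OCC[Si](C)(C)C)C2=C1CC[C@@](C)(O[Si](CC)(CC)CC)C2 | intermediate
25 | C8 methacrylate (4R,8R,10S): as 24 with C8–O-methacryloyl | C[C@]1(O)C[C@@H](OC(=O)C(C)=C)/C(=C(\COC(C)=O)C(=O)OCC[Si](C)(C)C)C2=C1CC[C@@](C)(O[Si](CC)(CC)CC)C2 | intermediate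
26 | hydroxy acid (4R,8R,10S): as 25 with free C4–OH and C12 carboxylic acid | C[C@]1(O)C[C@@H](OC(=O)C(C)=C)/C(=C(\COC(C)=O)C(=O)O)C2=C1CC[C@@](C)(O)C2 | intermediate
27 | hydroperoxy hemiketal: ten-membered ring with C1(OOH) bridged by oxygen to C4 and C6 as 5-hydroxybutenolide (one regioisomer drawn) | C=C(C)C(=O)O[C@@H]1C[C@](C)(O)C2(OO)CC[C@](C)(CC3(O)OC(=O)C(COC(C)=O)=C31)O2 | intermediate (not isolated)
28 | transannular bis-hemiketal (4R,8R,10S; C1 and C6 epimers) | C=C(C)C(=O)O[C@@H]1C[C@](C)(O)C2(O)CC[C@](C)(CC3(O)OC(=O)C(COC(C)=O)=C31)O2 | intermediate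
29 | CNP0394509.1 | C=C(C)C(=O)O[C@@H]1C[C@](C)(O)C2=CC[C@](C)(/C=C3/OC(=O)C(COC(C)=O)=C31)O2 | target

**Step count and risks**

Total step count: 20. Longest linear sequence: 16 steps (steps 1–6 and 11–20, from (R)-linalool).

Steps most likely to fail:

Step 14. Protodemetallation of the alkenyl–metal species may outrun its addition to the hindered methyl ketone, and the facial preference at C10 may be weaker than argued. The closure would then be changed from a stoichiometric chromium-mediated addition to a catalytic boron-to-rhodium transfer. Setting out from 21, Miyaura borylation (B2pin2, PdCl2(dppf), KOAc, dioxane, 80 °C) should give the C1 alkenyl pinacolboronate F1. [Rh(OH)(cod)]2 (5 mol %) in dioxane/H2O at 60 °C should then pass the alkenyl group to monovalent rhodium and insert the C10 ketone (intramolecular rhodium-catalysed 1,2-addition of an organoboron reagent), returning to the route at 22.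

Step 15. The borane may ionise the tertiary allylic C10–OH or attack the silyl ether instead of cleaving only the C13–O bond. The ether would then be opened by acylative cleavage, which needs no strong Lewis acid and installs the C8 ester in the same event. Setting out from 22, methacryloyl chloride and NaI in MeCN at 0 °C (acyl iodide formed in the flask, acylation of the ring oxygen, iodide attack at primary allylic C13) should give the iodo methacrylate F2. Bu4NOAc in acetone would then give 25, where the route is rejoined without passing through 23 and 24.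

Step 20. Base-induced β-elimination across C5–H/C4–O, or ionisation of only one of the two hemiketals, may spoil the one-pot double dehydration. The two hydroxyls would then first be made into leaving groups and expelled under Lewis-acid E1 conditions. Setting out from 28, Ac2O/pyridine/DMAP (CH2Cl2, 0 °C) should give the bis(hemiketal acetate) F3. Me3SiOTf/i-Pr2NEt (CH2Cl2, −78 → 0 °C; ionisation of both ketal acetates to oxocarbenium ions and loss of H2 and H5) should give the C10 trimethylsilyl ether of the target F4, and citric acid in MeOH would remove the silyl group to return to the route at 29.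

**Further compounds**

F1 | step 14 | 2-(trimethylsilyl)ethyl (5R)-4-[(5R)-5-methyl-2-(4,4,5,5-tetramethyl-1,3,2-dioxaborolan-2-yl)-5-(triethylsilyloxy)cyclohex-1-enyl]-5-(2-oxopropyl)-2,5-dihydrofuran-3-carboxylate | C[C@]1(O[Si](CC)(CC)CC)CC(=C(B3OC(C)(C)C(C)(C)O3)CC1)C2=C(C(=O)OCC[Si](C)(C)C)CO[C@@H]2CC(C)=O
F2 | step 15 | iodo methacrylate (4R,8R,10S): as 25 with CH2I in place of CH2OAc | C[C@]1(O)C[C@@H](OC(=O)C(C)=C)/C(=C(\CI)C(=O)OCC[Si](C)(C)C)C2=C1CC[C@@](C)(O[Si](CC)(CC)CC)C2
F3 | step 20 | bis(hemiketal acetate) of 28 (C1–OAc and C6–OAc) | C=C(C)C(=O)O[C@@H]1C[C@](C)(O)C2(OC(C)=O)CC[C@](C)(CC3(OC(C)=O)OC(=O)C(COC(C)=O)=C31)O2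
F4 | step 20 | C10 trimethylsilyl ether of the target | C=C(C)C(=O)O[C@@H]1C[C@](C)(O[Si](C)(C)C)C2=CC[C@](C)(/C=C3/OC(=O)C(COC(C)=O)=C31)O2
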